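**The pitfall.** A quench that eats a given share of the starting material need not cost that many points of product while conversion is partial. If one protic impurity destroys one starting material, the larch and alder runs lose 0.833% and 3.71% of the charge. Yet after 40.0 h their product reads 23.1% and 22.3%, a gap of 0.8 percentage points, which is smaller than the 2.9 points between the two losses.

in all of them: starting material 0.24 M

| flask | protic impurity | remark | time |
|---|---|---|---|
| larch | 0.0020 M | run made earlier |  |
| alder | 0.0089 M | run made earlier |  |
| south-west | 0.00300 M |  | 3.0 d |
| north-east | 0.00600 M |  | 3.0 d |
| north-west | 0.0120 M |  | 3.0 d |

- larch (time / h: product / %, starting material / %): 10.0: 4.0, 31.0; 20.0: 10.3, 20.7; 25.0: 13.5, 18.2; 40.0: 23.1, 12.7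
- alder (time / h: product / %, starting material / %): 5.00: 1.8, 44.2; 12.0: 5.1, 26.5; 25.0: 13.3, 17.3; 40.0: 22.3, 12.2

(standard deviation of a reading: 0.5 percentage points)

- reactions considered so far: intermediate D <-> product; intermediate B <-> intermediate C; intermediate A -> intermediate D; starting material + protic impurity -> quenched substrate; starting material <-> intermediate B; starting material <-> intermediate A
- "hardly changes" means that all values lie within two and a half points (for a concentration: within two and a half percent of the largest)

* amount of product at the end, in percent of the starting material charged for south-west, north-east, north-west, in this order
* the shape of the row from first to last (rises, then falls / falls all the way / falls, then rises / hardly changes / rises all the way)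

**The ladder.** We take the quench as the first rung, with protic impurity as its limiting reagent; the readings do not show this directly. On the next rung, starting material in the larch run is down to 31.0% after 10.0 h, while product reads 4.0%, so 65.0% of the charge stands in forms we do not read. On the last rung, product climbs. At 40.0 h the larch run has 23.1% of product, and the unread part is still 64.2%. The larch product is still rising at its last reading, and we expect the asked flasks to be on this rung at 3.0 d.

**The join.** At the early end, the quench leaves a surviving share of one minus the impurity's charge over the starting material's. At the late end, if the later steps are first order, product scales with that share. Dividing the product at 40.0 h by the surviving share gives 23.3% for larch and 23.2% for alder, with a scatter of 0.5 points on each reading. So we commit to the survivor ratio, the surviving share of north-west over that of south-west: 0.962. It needs no product level.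

**The forecast.** The forecast gives 40.8%, 40.3% and 39.2%, and calls the impurity “a stoichiometric tax, not a kinetic switch”. Its shape is "hardly changes". At its level, our ratio means a drop of 1.5 points across the row, inside the stated margin, so we agree on the shape.

**The result.** The flasks give 35.2%, 34.7% and 33.9%, so the row hardly changes, at a level below the forecast's. In north-west at 3.0 d, quenched substrate stands at 5.00% with 0% of the protic impurity left. The survivor ratio times the south-west product gives 33.9%, against 33.9% found in north-west. After 30.0 d, south-west holds 50.1% of product, the ratio makes that 48.2%, and north-west holds 48.2%.

    intermediate D ⇌ product (K = 1.10, k = 0.00130 min⁻¹)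
    intermediate B ⇌ intermediate C (K = 0.140, k = 8.80 × 10⁻⁴ min⁻¹)
    intermediate A → intermediate D (k = 5.70 × 10⁻⁴ min⁻¹)
    starting material + protic impurity → quenched substrate (k = 0.130 M⁻¹ min⁻¹)
    starting material ⇌ intermediate B (K = 2.80, k = 1.60 × 10⁻⁴ min⁻¹)
    starting material ⇌ intermediate A (K = 2.20, k = 0.00310 min⁻¹)

The readings come from a simulation for an exercise; scatter was added.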